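**Retrosynthetic overview**
- The biaryl bond, the oxygenation pattern and the free/methylated phenol pattern are taken intact from ellagic acid (1). Its two lactone oxygens are exactly the two phenols that stay free, so O-methylation gives 2.
- Each lactone carbonyl carbon is the future benzylic CH2: half-reduction of 2 gives bis-lactol 3, a masked dialdehyde.
- Key disconnection, made twice in one flask, is ArCH2–C(O)CH3: an aldehyde carbon (electrophile) is joined to an acetyl anion equivalent. Ethyl vinyl ether (4) and Ph3P·HBr (5) give salt 6, whose ylide 7 olefinates the opened dialdehyde 8; hydrolysis of bis-enol ether 9 gives target 10.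
- No ring is formed. The two lactone rings of 1 are opened in the key step, which frees the biaryl axis.

Assumption: the SMILES has no stereocentre and no axial descriptor, so the target is taken as the constitution drawn and is obtained as the racemic (unspecified) biaryl atropisomer.

**Route**

Step 1
Reactants: 1 ellagic acid (2,3,7,8-tetrahydroxychromeno[5,4,3-cde]chromene-5,10-dione), dried
Product: 2 3,3′,4,4′-tetra-O-methylellagic acid (2,3,7,8-tetramethoxychromeno[5,4,3-cde]chromene-5,10-dione)
Conditions: MeI (6 equiv), K2CO3 (6 equiv), dry DMF, 50 °C, 24 h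
Reagents that add atoms: iodomethane, CI
Why: Williamson ether synthesis; only the four free phenols can be alkylated, because the other two oxygens are held as aryl lactones under anhydrous carbonate conditions.

Step 2
Reactants: 2 3,3′,4,4′-tetra-O-methylellagic acid
Product: 3 2,3,7,8-tetramethoxy-5,10-dihydrochromeno[5,4,3-cde]chromene-5,10-diol (bis-lactol, mixture of lactol epimers)
Conditions: i-Bu2AlH (DIBAL-H, 2.4 equiv), CH2Cl2–THF, −78 °C, 2 h; then aq. KNaC4H4O6 (Rochelle salt), rt
Reagents that add atoms: none
Why: DIBAL-H half-reduction of an aryl lactone stops at the aluminium hemiacetal at −78 °C (as for coumarin-type lactones), and the two lactol stereocentres form as an epimeric mixture that is irrelevant because both are destroyed in step 4.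

Step 3
Reactants: 4 ethyl vinyl ether; 5 triphenylphosphine hydrobromide
Product: 6 (1-ethoxyethyl)triphenylphosphonium bromide (racemic)
Conditions: CH2Cl2, 0 °C → rt, 3 h; precipitate with Et2O
Reagents that add atoms: none
Why: Markovnikov hydrophosphination of an enol ether (protonation to the oxocarbenium ion, capture by Ph3P), the known route to α-alkoxyalkylphosphonium salts from dihydropyran.

Step 4
Reactants: 3 bis-lactol; 6 (1-ethoxyethyl)triphenylphosphonium bromide
Product: 10 1,1′-(6,6′-dihydroxy-4,4′,5,5′-tetramethoxybiphenyl-2,2′-diyl)bis(propan-2-one) (target), via phosphorus ylide 7 (not isolated), via dialdehyde dipotassium salt 8 (not isolated), via bis-enol ether dipotassium salt 9 (not isolated)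
Conditions: 6 (6 equiv), KN(SiMe3)2 (KHMDS, 8 equiv), THF, −78 °C; add 3, −78 °C → rt; then 2 M HCl aq, rt, 2 h
Reagents that add atoms: water, O
Why: Base opens each lactol to its phenoxide-aldehyde, the α-ethoxy ylide 7 (a masked acetyl anion whose nucleophilic carbon becomes the ketone carbonyl) performs a twofold Wittig olefination, and acid hydrolysis of the enol ethers (E/Z mixture converges) unveils both methyl ketones and reprotonates the phenols; no stereocentre remains and the axis forms as the racemate.

**Compound list**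
1 | ellagic acid | Oc1cc2C(=O)Oc3c(O)c(O)cc4C(=O)Oc(c1O)c2c34 | starting material
2 | 3,3′,4,4′-tetra-O-methylellagic acid | COc1cc2C(=O)Oc3c(OC)c(OC)cc4C(=O)Oc(c1OC)c2c34 | intermediate
3 | 2,3,7,8-tetramethoxy-5,10-dihydrochromeno[5,4,3-cde]chromene-5,10-diol (bis-lactol, epimer mixture) | COc1cc2C(O)Oc3c(OC)c(OC)cc4C(O)Oc(c1OC)c2c34 | intermediate
4 | ethyl vinyl ether | C=COCC | starting material
5 | triphenylphosphine hydrobromide | [Br-].[PH+](c1ccccc1)(c1ccccc1)c1ccccc1 | starting material
6 | (1-ethoxyethyl)triphenylphosphonium bromide (racemic) | CCOC(C)[P+](c1ccccc1)(c1ccccc1)c1ccccc1.[Br-] | intermediate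
7 | (1-ethoxyethylidene)triphenylphosphorane (phosphorus ylide) | CCOC(C)=P(c1ccccc1)(c1ccccc1)c1ccccc1 | intermediate
8 | 6,6′-dihydroxy-4,4′,5,5′-tetramethoxybiphenyl-2,2′-dicarbaldehyde, dipotassium salt | [K+].[K+].COc1cc(C=O)c(-c2c(C=O)cc(OC)c(OC)c2[O-])c([O-])c1OC | intermediate
9 | 2,2′-bis(2-ethoxyprop-1-en-1-yl)-4,4′,5,5′-tetramethoxybiphenyl-6,6′-diol, dipotassium salt (E/Z mixture) | [K+].[K+].CCOC(C)=Cc1cc(OC)c(OC)c([O-])c1-c1c(C=C(C)OCC)cc(OC)c(OC)c1[O-] | intermediate
10 | 1,1′-(6,6′-dihydroxy-4,4′,5,5′-tetramethoxybiphenyl-2,2′-diyl)bis(propan-2-one) | COc1cc(CC(C)=O)c(-c2c(CC(C)=O)cc(OC)c(OC)c2O)c(O)c1OC | target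

**Step count**
Total steps: 4. Longest linear sequence: 3 (steps 1, 2 and 4); step 3 is a one-step side branch that makes the reagent.

**Three steps most likely to fail, with fallbacks**

Most at risk is step 4: the hindered α-alkoxy ylide may decompose before it olefinates the two ortho-aryl aldehydes. The fallback sets out from 3 and returns at 10, and replaces the ylide by a catalytic acyl anion. An N-heterocyclic-carbene crossed acyloin condensation of 3 with excess acetaldehyde is run with 3-benzyl-5-(2-hydroxyethyl)-4-methylthiazolium chloride (20 mol %) and Cs2CO3 in THF at rt. Acetaldehyde acts as the Breslow donor and the opened lactol as acceptor. This gives the bis(α-hydroxy ketone) 1,1′-(6,6′-dihydroxy-4,4′,5,5′-tetramethoxybiphenyl-2,2′-diyl)bis(1-hydroxypropan-2-one) F1. Reductive cleavage of the benzylic C–O bond α to each ketone with SmI2 (THF–MeOH, −78 °C) then gives 10.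

Second is step 2: 2 is poorly soluble, and the aryl-ester hemiacetal can collapse and over-reduce to the benzylic alcohol. The fallback sets out from 2 and returns at 3. Both lactones are opened with MeNH(OMe)·HCl/AlMe3 (CH2Cl2, reflux) to the bis-Weinreb amide 6,6′-dihydroxy-N,N′,4,4′,5,5′-hexamethoxy-N,N′-dimethylbiphenyl-2,2′-dicarboxamide F2. Reduction with excess LiAlH4 (THF, −20 °C) stops at the chelated aldehyde stage, and work-up gives 3.

Third is step 1: ellagic acid is insoluble, and carbonate with traces of water can open the lactones and over-methylate. The fallback sets out from 1 and returns at 2, and makes the lactone opening deliberate. Exhaustive methylation (Me2SO4, aq. NaOH, reflux, then acidify) gives 4,4′,5,5′,6,6′-hexamethoxybiphenyl-2,2′-dicarboxylic acid F3. SOCl2 at reflux converts it to 4,4′,5,5′,6,6′-hexamethoxybiphenyl-2,2′-dicarbonyl dichloride F4. On heating, F4 lactonises onto the only methoxy groups within reach (6 and 6′) with loss of methyl chloride, re-forming 2.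

**Further compounds**
F1 | step 4 | 1,1′-(6,6′-dihydroxy-4,4′,5,5′-tetramethoxybiphenyl-2,2′-diyl)bis(1-hydroxypropan-2-one) (diastereomer mixture) | CC(=O)C(O)c1cc(OC)c(OC)c(O)c1-c1c(C(O)C(C)=O)cc(OC)c(OC)c1O
F2 | step 2 | 6,6′-dihydroxy-N,N′,4,4′,5,5′-hexamethoxy-N,N′-dimethylbiphenyl-2,2′-dicarboxamide | CON(C)C(=O)c1cc(OC)c(OC)c(O)c1-c1c(C(=O)N(C)OC)cc(OC)c(OC)c1O
F3 | step 1 | 4,4′,5,5′,6,6′-hexamethoxybiphenyl-2,2′-dicarboxylic acid | COc1cc(C(O)=O)c(-c2c(C(O)=O)cc(OC)c(OC)c2OC)c(OC)c1OC
F4 | step 1 | 4,4′,5,5′,6,6′-hexamethoxybiphenyl-2,2′-dicarbonyl dichloride | COc1cc(C(Cl)=O)c(-c2c(C(Cl)=O)cc(OC)c(OC)c2OC)c(OC)c1OC
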